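## Retrosynthetic overview

1. The γ-lactone is closed last, by oxidising C15 of a 13-vinyl-16-hydroxy spiro-ether (lactol, then lactone); the C16–O bond is already in place.
2. The spiro-tetrahydrofuran (C9–O–C13) comes from capture of a C13–C15 allyl cation equivalent by the 9α-hydroxyl. The cation equivalent is a π-allylpalladium species made from a 13,16-vinyl oxirane. This mirrors the biosynthetic closure to 9,13-epoxylabd-14-ene, and the ligand sets C13 from an epimeric mixture.
3. Ring B: 6-oxo-7β-ol ⇐ acyloin shift of a 6-hydroxy-7-ketone ⇐ 9α-hydroxy-7-ketone ⇐ 8α,9α-epoxy-7-ketone ⇐ Δ8-7-ketone ⇐ Δ8 alkene.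
4. Vinyl oxirane ⇐ chloromethyl ketone + vinylmagnesium bromide ⇐ C13 methyl ketone from sclareol.
5. Ring order: decalin (rings A and B, C5, C10) taken from sclareol, then the tetrahydrofuran, then the lactone.

Assumption: the (S,S)-Trost ligand is taken to give the 13R ether, by analogy with alcohol additions to 2-alkyl-2-vinyloxiranes; if the first run shows the opposite sense, the (R,R)-ligand is used with no other change.

## Route

Step 1
Reactants: 1 (−)-sclareol, (13R)-labd-14-ene-8α,13-diol
Product: 2 8α-hydroxy-14,15-dinorlabdan-13-one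
Conditions: KMnO4, acetone/H2O, 0 °C to rt
Reagents that add atoms: none
Why: Oxidative degradation of the vinyl carbinol (permanganate cleavage of the alkene, then oxidative decarboxylation of the α-hydroxy acid) gives the C13 methyl ketone, a classical sclareol degradation; no stereocentre is touched, and C5 and C10 of the target come from sclareol.

Step 2
Reactants: 2 8α-hydroxy-14,15-dinorlabdan-13-one
Product: 3 14,15-dinorlabd-8-en-13-one
Conditions: I2 (10 mol%), benzene, reflux
Reagents that add atoms: none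
Why: Iodine-catalysed E1 dehydration of the tertiary alcohol under equilibrating conditions drains the Δ7, Δ8(17) and cyclic enol-ether isomers to the tetrasubstituted Δ8(9) alkene (thermodynamic control); C8 and C9 become sp2 and are rebuilt in steps 6 and 7.

Step 3
Reactants: 3 14,15-dinorlabd-8-en-13-one
Product: 5 16-chloro-14,15-dinorlabd-8-en-13-one, via silyl enol ether 4 (not isolated)
Conditions: LDA (LiN(iPr)2), THF, −78 °C; TMSCl; then NCS, THF, 0 °C
Reagents that add atoms: N-chlorosuccinimide, O=C1CCC(=O)N1Cl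
Why: Kinetic deprotonation of the methyl ketone at the methyl group, silyl trapping and electrophilic chlorination of the terminal silyl enol ether give regioselective α-chlorination; no stereocentre is formed.

Step 4
Reactants: 5 16-chloro-14,15-dinorlabd-8-en-13-one
Product: 7 (13RS)-13,16-epoxylabda-8,14-diene, via chlorohydrin 6 (not isolated)
Conditions: CH2=CHMgBr, THF, −78 to 0 °C; then 2 M NaOH, rt
Reagents that add atoms: vinylmagnesium bromide, C=C[Mg]Br
Why: Grignard 1,2-addition to the α-chloro ketone followed by intramolecular Williamson closure of the chlorohydrin is the classical route to 2-substituted 2-vinyloxiranes; C13 is formed as both epimers on purpose, because step 10 is stereoconvergent.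

Step 5
Reactants: 7 (13RS)-13,16-epoxylabda-8,14-diene
Product: 8 (13RS)-13,16-epoxylabda-8,14-dien-7-one
Conditions: Rh2(cap)4 (cap = caprolactamate, 1 mol%), TBHP, K2CO3, CH2Cl2, rt
Reagents that add atoms: tert-butyl hydroperoxide, CC(C)(C)OO
Why: Dirhodium-catalysed allylic oxidation with TBHP (Doyle conditions) attacks the ring C7 methylene, whose axial C–H is aligned with the π bond while C11 is neopentyl, and gives the conjugated enone under mildly basic conditions that spare the vinyl oxirane; no stereocentre is formed.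

Step 6
Reactants: 8 (13RS)-13,16-epoxylabda-8,14-dien-7-one
Product: 9 (13RS)-8α,9α:13,16-diepoxylabd-14-en-7-one
Conditions: 30% H2O2, NaOH, MeOH, 0 °C to rt
Reagents that add atoms: hydrogen peroxide, OO
Why: Weitz–Scheffer nucleophilic epoxidation in which hydroperoxide adds to C9 axially from the α face, anti to the axial C10 methyl, so the oxygen that becomes the C9 ether oxygen is set α.

Step 7
Reactants: 9 (13RS)-8α,9α:13,16-diepoxylabd-14-en-7-one
Product: 10 (13RS)-13,16-epoxy-9α-hydroxylabd-14-en-7-one (8α-methyl, 8β-H)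
Conditions: SmI2 (2.2 equiv), THF/MeOH, −78 °C, 10 min
Reagents that add atoms: none
Why: Samarium diiodide reduction of the α,β-epoxy ketone (Molander) cleaves the C8–O bond and keeps the 9α-hydroxyl; C8 is α to the ketone and settles as the equatorial 8α-methyl under thermodynamic control (as in hispanolone), and the vinyl oxirane is not reduced at −78 °C without HMPA.

Step 8
Reactants: 10 (13RS)-13,16-epoxy-9α-hydroxylabd-14-en-7-one
Product: 13 (13RS)-13,16-epoxy-6α,9α-dihydroxylabd-14-en-7-one, via silyl enol ether 11 (not isolated), via 6-silyloxy ketone 12 (not isolated)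
Conditions: LiHMDS (LiN(SiMe3)2, 2.3 equiv), TMSCl, THF, −78 °C; DMDO, acetone/CH2Cl2, −78 to 0 °C; citric acid, MeOH, rt
Reagents that add atoms: dimethyldioxirane, CC1(C)OO1
Why: Rubottom oxidation: kinetic enolisation goes to the C6 methylene (C8 is a hindered methine next to the alkoxide), and DMDO epoxidises the silyl enol ether from the α face (the β face is blocked by C19 and C20) to give the 6α-ol after silyl migration; this C6 configuration is inconsequential because C6 becomes the carbonyl in step 9.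

Step 9
Reactants: 13 (13RS)-13,16-epoxy-6α,9α-dihydroxylabd-14-en-7-one
Product: 15 (13RS)-13,16-epoxy-7β,9α-dihydroxylabd-14-en-6-one, via enediol 14 (not isolated)
Conditions: K2CO3 (0.5 equiv), MeOH, 0 °C to rt
Reagents that add atoms: none
Why: Base-mediated α-ketol (acyloin) tautomerisation through the enediol drains to the 6-oxo-7β-ol, because the C6 carbonyl removes the syn-axial strain between H6β and the C19 and C20 methyls and the new hydroxyl is equatorial; C7 is set by axial (α-face) protonation of the enediol, which is also the thermodynamic outcome, and C5 keeps the trans ring fusion.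

Step 10
Reactants: 15 (13RS)-13,16-epoxy-7β,9α-dihydroxylabd-14-en-6-one
Product: 16 (13R)-9α,13-epoxy-7β,16-dihydroxylabd-14-en-6-one
Conditions: Pd2(dba)3·CHCl3 (2.5 mol%), (S,S)-DACH-phenyl Trost ligand (7.5 mol%), Et3B (10 mol%), CH2Cl2, rt
Reagents that add atoms: none
Why: Proposed new method: zerovalent palladium ionises both C13 epimers of the vinyl oxirane to a zwitterionic π-allylpalladium alkoxide (a metal-bound C13–C15 allyl cation, as in the biosynthetic closure to 9,13-epoxylabd-14-ene), the diastereomeric complexes interconvert by π–σ–π faster than they are trapped, the borane bridges the C16 alkoxide and the 9α-hydroxyl and delivers O9 to the substituted terminus in a 5-exo closure (the 7β-hydroxyl would need a seven-membered ring), and the ligand chooses the C13 face to give 13R; the closest known reaction is the Trost palladium/borane dynamic kinetic asymmetric addition of alcohols to isoprene monoxide and 2-alkyl-2-vinyloxiranes, here extended to an intramolecular tertiary alcohol.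

Step 11
Reactants: 16 (13R)-9α,13-epoxy-7β,16-dihydroxylabd-14-en-6-one
Product: 18 (13R)-9α,13-epoxy-7β,15,16-trihydroxylabdan-6-one, via B-alkyl-9-BBN adduct 17 (not isolated)
Conditions: 9-BBN (excess), THF, 0 °C to rt; NaBO3·4H2O, H2O, rt
Reagents that add atoms: sodium perborate, [Na+].[O-]B1OO1
Why: Hydroboration–oxidation: 9-BBN adds only to the monosubstituted vinyl group with anti-Markovnikov regiochemistry and does not reduce the very hindered C6 ketone, and perborate avoids alkaline peroxide cleavage of the α-ketol; no stereocentre is formed.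

Step 12
Reactants: 18 (13R)-9α,13-epoxy-7β,15,16-trihydroxylabdan-6-one
Product: 20 (13R)-9α,13-epoxy-7β-hydroxy-6-oxolabdan-15,16-olide (CNP0291402.1), via lactol 19 (not isolated)
Conditions: TEMPO (20 mol%), PhI(OAc)2 (2.5 equiv), CH2Cl2, rt
Reagents that add atoms: none
Why: TEMPO/PhI(OAc)2 oxidative lactonisation of the 1,4-diol: the unhindered C15 primary alcohol is oxidised before the neopentyl C16 alcohol, the lactol closes and is oxidised to the 15,16-olide, the hindered secondary 7β-hydroxyl is left alone, and the neutral conditions avoid retro-oxa-Michael epimerisation at C13.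

## Compound list

1 | (−)-sclareol, (13R)-labd-14-ene-8α,13-diol | C[C@@]1(O)CC[C@H]2C(C)(C)CCC[C@]2(C)[C@H]1CC[C@@](C)(O)C=C | starting material
2 | 8α-hydroxy-14,15-dinorlabdan-13-one | C[C@@]1(O)CC[C@H]2C(C)(C)CCC[C@]2(C)[C@H]1CCC(C)=O | intermediate
3 | 14,15-dinorlabd-8-en-13-one | CC1=C(CCC(C)=O)[C@@]2(C)CCCC(C)(C)[C@@H]2CC1 | intermediate
4 | 13-(trimethylsilyloxy)-14,15-dinorlabda-8,13(16)-diene (silyl enol ether) | CC1=C(CCC(=C)O[Si](C)(C)C)[C@@]2(C)CCCC(C)(C)[C@@H]2CC1 | intermediate
5 | 16-chloro-14,15-dinorlabd-8-en-13-one | CC1=C(CCC(=O)CCl)[C@@]2(C)CCCC(C)(C)[C@@H]2CC1 | intermediate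
6 | (13RS)-16-chlorolabda-8,14-dien-13-ol (chlorohydrin) | CC1=C(CCC(O)(CCl)C=C)[C@@]2(C)CCCC(C)(C)[C@@H]2CC1 | intermediate
7 | (13RS)-13,16-epoxylabda-8,14-diene (both C13 epimers) | CC1=C(CCC3(CO3)C=C)[C@@]2(C)CCCC(C)(C)[C@@H]2CC1 | intermediate
8 | (13RS)-13,16-epoxylabda-8,14-dien-7-one | CC1=C(CCC3(CO3)C=C)[C@@]2(C)CCCC(C)(C)[C@@H]2CC1=O | intermediate
9 | (13RS)-8α,9α:13,16-diepoxylabd-14-en-7-one | C[C@@]12C(=O)C[C@H]3C(C)(C)CCC[C@]3(C)[C@]1(CCC4(CO4)C=C)O2 | intermediate
10 | (13RS)-13,16-epoxy-9α-hydroxylabd-14-en-7-one (8α-methyl) | C[C@@H]1C(=O)C[C@H]2C(C)(C)CCC[C@]2(C)[C@@]1(O)CCC3(CO3)C=C | intermediate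
11 | (13RS)-13,16-epoxy-7-(trimethylsilyloxy)labda-6,14-dien-9α-ol (silyl enol ether) | C[C@@H]1C(O[Si](C)(C)C)=C[C@H]2C(C)(C)CCC[C@]2(C)[C@@]1(O)CCC3(CO3)C=C | intermediate
12 | (13RS)-13,16-epoxy-9α-hydroxy-6α-(trimethylsilyloxy)labd-14-en-7-one | C[C@@H]1C(=O)[C@H](O[Si](C)(C)C)[C@H]2C(C)(C)CCC[C@]2(C)[C@@]1(O)CCC3(CO3)C=C | intermediate
13 | (13RS)-13,16-epoxy-6α,9α-dihydroxylabd-14-en-7-one | C[C@@H]1C(=O)[C@H](O)[C@H]2C(C)(C)CCC[C@]2(C)[C@@]1(O)CCC3(CO3)C=C | intermediate
14 | (13RS)-13,16-epoxylabda-6,14-diene-6,7,9α-triol (enediol) | C[C@@H]1C(O)=C(O)[C@H]2C(C)(C)CCC[C@]2(C)[C@@]1(O)CCC3(CO3)C=C | intermediate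
15 | (13RS)-13,16-epoxy-7β,9α-dihydroxylabd-14-en-6-one | C[C@@H]1[C@@H](O)C(=O)[C@H]2C(C)(C)CCC[C@]2(C)[C@@]1(O)CCC3(CO3)C=C | intermediate
16 | (13R)-9α,13-epoxy-7β,16-dihydroxylabd-14-en-6-one | C[C@@H]1[C@@H](O)C(=O)[C@H]2C(C)(C)CCC[C@]2(C)[C@@]12CC[C@@](C=C)(CO)O2 | intermediate
17 | B-alkyl-9-BBN adduct of 16 at C15 (hydroxyls drawn free) | C[C@@H]1[C@@H](O)C(=O)[C@H]2C(C)(C)CCC[C@]2(C)[C@@]12CC[C@@](CCB3C4CCCC3CCC4)(CO)O2 | intermediate
18 | (13R)-9α,13-epoxy-7β,15,16-trihydroxylabdan-6-one | C[C@@H]1[C@@H](O)C(=O)[C@H]2C(C)(C)CCC[C@]2(C)[C@@]12CC[C@@](CCO)(CO)O2 | intermediate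
19 | (13R)-9α,13:15,16-diepoxy-7β,15-dihydroxylabdan-6-one (lactol, closed form of the 15-aldehyde) | C[C@@H]1[C@@H](O)C(=O)[C@H]2C(C)(C)CCC[C@]2(C)[C@@]12CC[C@@]1(COC(O)C1)O2 | intermediate
20 | (13R)-9α,13-epoxy-7β-hydroxy-6-oxolabdan-15,16-olide (CNP0291402.1) | C[C@@H]1[C@@H](O)C(=O)[C@H]2C(C)(C)CCC[C@]2(C)[C@@]12CC[C@@]1(COC(=O)C1)O2 | target

## Step count and risk

Total steps: 12. Longest linear sequence: 12 (fully linear from sclareol).

**Step 10 (palladium etherification).** A hindered tertiary alcohol has not been used this way, and the ligand may not override the substrate. The fallback sets out from 15 and returns at 20, replacing allylic substitution by conjugate addition. Hydroboration–oxidation of the vinyl group of 15 (9-BBN; NaBO3) gives (13RS)-13,16-epoxy-7β,9α,15-trihydroxylabdan-6-one F1. TEMPO/PhI(OAc)2 followed by Et3N oxidises C15 to the aldehyde, the β,γ-epoxy aldehyde opens by β-elimination to the γ-hydroxy enal, and its lactol is oxidised on to 7β,9α-dihydroxy-6-oxolabd-13-en-15,16-olide F2. Catalytic DBU in CH2Cl2 then effects the reversible oxa-Michael addition of the 9α-hydroxyl to the butenolide. This gives 20 together with (13S)-9α,13-epoxy-7β-hydroxy-6-oxolabdan-15,16-olide F3; the two are separated by chromatography and F3 is re-equilibrated.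

**Step 9 (acyloin shift).** The equilibrium may be incomplete, or retro-aldol and dehydration of the β-hydroxy ketone may compete. The fallback sets out from 13 and returns at 15, replacing the equilibration by a redox and protecting-group transposition. Hydroxyl-directed reduction of 13 with Me4NBH(OAc)3 in MeCN/AcOH at −30 °C delivers hydride to C7 from the α face (syn to the 9α-hydroxyl) and gives (13RS)-13,16-epoxylabd-14-ene-6α,7β,9α-triol F4. TBSCl/imidazole silylates the less hindered 7β-hydroxyl to give (13RS)-7β-(tert-butyldimethylsilyloxy)-13,16-epoxylabd-14-ene-6α,9α-diol F5. Dess–Martin periodinane oxidises the 6-hydroxyl to give (13RS)-7β-(tert-butyldimethylsilyloxy)-13,16-epoxy-9α-hydroxylabd-14-en-6-one F6. TBAF buffered with AcOH then releases 15.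

**Step 5 (allylic oxidation).** Oxidation may also occur at C11, or the vinyl oxirane may not survive. The fallback sets out from 7 and returns at 8, replacing C–H oxidation by an ene reaction and oxidative transposition. Singlet oxygen (O2, tetraphenylporphyrin, hν, CH2Cl2, −20 °C) adds to C9 from the α face with shift of the alkene to give (13RS)-13,16-epoxy-9α-hydroperoxylabda-7,14-diene F7. PPh3 reduces it in the same flask to (13RS)-13,16-epoxylabda-7,14-dien-9α-ol F8. Babler–Dauben oxidative 1,3-transposition of this tertiary allylic alcohol (PCC buffered with NaOAc, or an oxoammonium salt) gives 8.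

## Further compounds

F1 | step 10 | (13RS)-13,16-epoxy-7β,9α,15-trihydroxylabdan-6-one | C[C@@H]1[C@@H](O)C(=O)[C@H]2C(C)(C)CCC[C@]2(C)[C@@]1(O)CCC3(CO3)CCO
F2 | step 10 | 7β,9α-dihydroxy-6-oxolabd-13-en-15,16-olide | C[C@@H]1[C@@H](O)C(=O)[C@H]2C(C)(C)CCC[C@]2(C)[C@@]1(O)CCC3=CC(=O)OC3
F3 | step 10 | (13S)-9α,13-epoxy-7β-hydroxy-6-oxolabdan-15,16-olide | C[C@@H]1[C@@H](O)C(=O)[C@H]2C(C)(C)CCC[C@]2(C)[C@@]12CC[C@]1(COC(=O)C1)O2
F4 | step 9 | (13RS)-13,16-epoxylabd-14-ene-6α,7β,9α-triol | C[C@@H]1[C@@H](O)[C@H](O)[C@H]2C(C)(C)CCC[C@]2(C)[C@@]1(O)CCC3(CO3)C=C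
F5 | step 9 | (13RS)-7β-(tert-butyldimethylsilyloxy)-13,16-epoxylabd-14-ene-6α,9α-diol | C[C@@H]1[C@@H](O[Si](C)(C)C(C)(C)C)[C@H](O)[C@H]2C(C)(C)CCC[C@]2(C)[C@@]1(O)CCC3(CO3)C=C
F6 | step 9 | (13RS)-7β-(tert-butyldimethylsilyloxy)-13,16-epoxy-9α-hydroxylabd-14-en-6-one | C[C@@H]1[C@@H](O[Si](C)(C)C(C)(C)C)C(=O)[C@H]2C(C)(C)CCC[C@]2(C)[C@@]1(O)CCC3(CO3)C=C
F7 | step 5 | (13RS)-13,16-epoxy-9α-hydroperoxylabda-7,14-diene | CC1=CC[C@H]2C(C)(C)CCC[C@]2(C)[C@@]1(OO)CCC3(CO3)C=C
F8 | step 5 | (13RS)-13,16-epoxylabda-7,14-dien-9α-ol | CC1=CC[C@H]2C(C)(C)CCC[C@]2(C)[C@@]1(O)CCC3(CO3)C=C
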